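**Compound numbers used throughout:** 1 guaiacol; 2 guaiacol MOM ether; 3 3-fluoroanisole; 4–8 intermediates of the key step that are not isolated; 9 mono-MOM biphenol; 10 biphenol; 11 dibromide; 12 methyl acrylate; 13 bis-acrylate; 14 saturated diester; 15 target.

## The problem

Compound 15 is a C2-symmetric biphenyl built from two dihydroferulic acid units joined through the ring carbons ortho to their phenolic hydroxyl groups. Each ring is 1,2,3,5-tetrasubstituted: C1 carries the other ring, C2 the hydroxyl, C3 the methoxy group and C5 the 2-carboxyethyl chain. The central task is therefore a biaryl bond flanked on both sides by oxygen and placed with unambiguous regiochemistry. There is no stereocenter, and the axis, with only the two hydroxyl groups as ortho substituents, is not a stable stereogenic element, so no stereochemical control is needed. The sensitive part is the pair of electron-rich 2-methoxyphenols, which one-electron oxidants, or air in base, convert to quinones and oligomers; oxidants and aerobic alkaline conditions must be kept away from the free phenols. The two chains are identical and sit para to the hydroxyl groups, the position at which a 2,6-disubstituted phenol reacts with electrophiles, so they can be attached late and both at once. The feature that opens the key step is the contiguous triad C1 (aryl), C2 (OH), C3 (OMe) in each ring. It is the pattern left when 3-methoxybenzyne accepts an aryl nucleophile at C1 and an oxygen electrophile at C2, and the partner ring shows the same triad as an ortho-lithiated, O-protected guaiacol.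

## Retrosynthesis

**15 back to 14 and 13.** No skeletal bond is cut in the first two moves. The acids of 15 are traced to the methyl esters of 14, and the saturated chains of 14 to the (E,E)-bis-acrylate 13. Carrying the acids as esters keeps every intermediate neutral and chromatographable and leaves the single aqueous base treatment to the end. Compound 13 is chosen because an aryl–vinyl bond is far easier to make than an aryl–alkyl bond. The forward steps are a hydrogenation that must leave the arenes alone and an ester hydrolysis run with exclusion of air.

**13 back to 11 and 12.** The two C5–Cβ (aryl–vinyl) bonds are cut. A cut at the benzylic CH2–CH2 bond would require a bis-benzylic electrophile on an oxidisable phenol, and a cut at CH2–CO2H would require C1 chemistry on a styrene. The aryl–vinyl cut brings the whole three-carbon chain from methyl acrylate 12 at the carboxylic acid oxidation level and asks only for a leaving group para to each hydroxyl. Dibromide 11 has lost both chains. The forward reaction is a twofold Heck vinylation of an electron-rich bromophenol that must go to completion at both sites.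

**11 back to 10 and 9.** Removing the two C5–Br bonds gives biphenol 10. The halogen enters by electrophilic substitution, and this must be done on the free bisphenol: only the hydroxyl group directs to C5 (para to OH, meta to OMe), whereas with an ether at C2 the methoxy group would steer to C4 and C6. The MOM group of 9 is therefore removed before bromination. Biphenol 10 is the bare 2,2'-dihydroxy-3,3'-dimethoxybiphenyl core.

**9 back to 2 and 3 (key disconnection).** In 9 the C1–C1' biaryl bond and the C2–O bond of the unprotected ring are cut together.
- This returns two monocyclic arenes, 2 and 3, neither pre-halogenated at the coupling carbon nor pre-borylated.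
- The neighbouring options are weaker here. Oxidative coupling of a guaiacol with a free para position gives ortho–ortho, ortho–para, para–para and C–O linked products. A cross-coupling needs an ortho-halophenol and an ortho-boronate, each made by metalation anyway.
- The aryne route sets the ortho,ortho'-dioxygenated pattern by polar reactivity alone, with no phenol oxidation.
- The forward reaction requires three things: metalation of 2 next to OMOM and of 3 between F and OMe, attack of the aryllithium at the aryne carbon remote from OMe, and suppression of aryne capture by its own precursor.
- MOM is chosen because it is the strongest oxygen director on the nucleophile, inert to aryllithiums and removable with mild acid.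

**2 back to 1.** The O–CH2 bond of the acetal is cut. Methoxymethylation of guaiacol 1 gives 2. Compounds 1, 3 and 12 are purchased.

## Roads not taken

**Alternative 1: twofold para-quinone methide alkylation of malonate.**
- Cut: the two benzylic CH2–CH bonds.
- Forward key step: the bis-Mannich base A1 is heated with excess sodium dimethyl malonate A2. Each half expels its amine to give a para-quinone methide, which takes up the malonate and gives tetraester A3. Hydrolysis and double decarboxylation would then give 15.
- Merits: no transition metal and no halogenation. The Mannich reaction of biphenol 10 is para-selective for the same reason as the bromination. From 10 the sequence is three operations, against four in the chosen end game.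
- Weak points: a para-Mannich base lacks the intramolecular hydrogen bond that helps ortho isomers ionise, so quinone methide formation needs forcing conditions or prior quaternisation. The mono-benzylated malonate is still acidic and can capture a second quinone methide; with a bifunctional substrate this leads to oligomers unless A2 is used in large excess. The hot decarboxylation is run on an oxidisable bisphenol.
- Comparison: this road is one step shorter after the biaryl and palladium-free, but it says nothing about how the biaryl is made and would have to borrow 10 from the chosen plan. The chosen plan sets against the extra step a Heck reaction in which each C–Br bond can react only once, so no oligomer pathway exists.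

**Alternative 2: double para-Claisen rearrangement.**
- Cut: the two C5–CH2 bonds, traced back to the O-allyl groups of diallyl ether A4.
- Forward key step: heating A4 moves each allyl group first to a blocked ortho carbon (3,3 shift to a dienone that cannot enolise) and then on to C5 by a Cope shift, giving dehydrodieugenol A5.
- Merits: positional control is complete because both ortho positions are occupied. No reagent or metal is needed, and both chains arrive in one thermal step. In this respect it is better than bromination followed by Heck coupling.
- Weak points: the chain arrives as allyl, at the wrong oxidation level. Turning each terminal alkene into CH2CO2H needs anti-Markovnikov hydroboration and a two-stage oxidation to the acid. Those oxidations cannot be run on the free 2-methoxyphenols that the rearrangement has just released, so a protection and a deprotection are added. The end game grows to about five steps.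
- Comparison: like Alternative 1, it presupposes the biaryl. The chosen plan sets against its traceless, metal-free chain transfer that methyl acrylate 12 delivers the chain already at the acid oxidation level, so no oxidant meets the free phenols after the biaryl is made.

**Alternative 3: twofold cathodic hydrocarboxylation.**
- Cut: the two CH2–CO2H bonds.
- Forward key step: the bis-MOM divinylbiaryl A6 is electrolysed under carbon dioxide A7 with a proton donor. Carboxylation at each terminal vinyl carbon and protonation of the benzylic anion would give bis-MOM diacid A8, and acid then gives 15.
- Merits: the carboxyl carbon comes from A7, the acid is formed directly without ester hydrolysis, and atom economy is high. MOM ethers tolerate reductive conditions.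
- Weak points: para-oxygenated styrenes are reduced only at very negative potential. Three side reactions compete: capture of a second A7 by the benzylic anion (arylsuccinic acid), simple hydrogenation of the vinyl group and reductive dimerisation. The desired course has to win twice in one molecule. A6 itself needs the biaryl, a double protection and a twofold vinylation, and A8 needs deprotection, so the sequence is longer than Heck, hydrogenation and saponification from dibromide 11. Electrolysis equipment is also required.
- Comparison: it matches the chosen plan in the number of C–C bonds formed and beats it in atom economy. The chosen plan sets against this a carbon chain that arrives whole, so that where the carboxyl ends up is never in question.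

Key step: step 2

Assumption: the biaryl axis of 15, flanked only by the two hydroxyl groups, is taken to rotate freely, so the target is treated as achiral and no stereochemical element has to be set.

## Route

Step 1
Reactants: 1 guaiacol (2-methoxyphenol)
Product: 2 1-methoxy-2-(methoxymethoxy)benzene (guaiacol MOM ether)
Conditions: MOMCl (1.2 equiv), i-Pr2NEt (1.5 equiv), CH2Cl2, 0 °C to rt
Reagents that add atoms: chloromethyl methyl ether, COCCl
Why: O-alkylation of the phenol by the highly reactive alpha-chloro ether in the presence of an amine base (Williamson-type etherification); the resulting acetal is inert to organolithium reagents and serves as the ortho director in step 2.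

Step 2
Reactants: 2 1-methoxy-2-(methoxymethoxy)benzene; 3 3-fluoroanisole
Product: 9 3,3'-dimethoxy-2'-(methoxymethoxy)biphenyl-2-ol, via aryllithium 4 (not isolated), via 2-lithio-3-fluoroanisole 5 (not isolated), via 3-methoxybenzyne 6 (not isolated), via 2-lithiobiaryl 7 (not isolated), via lithium aryltrimethoxyborate 8 (not isolated)
Conditions: (a) 2 (2.2 equiv), n-BuLi (2.0 equiv), THF, 0 °C; (b) 3 (1.0 equiv), n-BuLi (1.0 equiv), THF, −78 °C; (c) solution (b) added slowly by cold cannula to solution (a) at −30 °C, then to 0 °C; (d) B(OMe)3, −78 °C to rt; (e) 30% H2O2, AcOH, 0 °C to rt
Reagents that add atoms: hydrogen peroxide, OO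
Why: Directed ortho-metalation puts lithium next to the OMOM group of 2 (the stronger director, giving 4) and between F and OMe of 3 (giving 5); both metalations are completed in separate flasks so that neither free n-BuLi nor unmetalated 3 meets the aryne. On warming, 5 loses LiF to give 3-methoxybenzyne 6, whose methoxy group withdraws sigma density and distorts the triple bond so that the carbon remote from OMe is the electrophilic terminus; 4 adds there and the new carbanion of 7 lies ortho to OMe, stabilised by induction and by lithium chelation to the neighbouring oxygens. B(OMe)3 converts 7 into borate 8, and peroxide oxidation (1,2-shift of the aryl group from boron to oxygen) replaces the C–B bond by C–OH, so the C1–C1' bond and the C2–O bond are both made in one pot. The closest known reaction type is the addition of aryllithium or aryl Grignard reagents to arynes generated from ortho-metalated haloarenes with electrophilic capture of the 2-biaryl metal species, combined with the standard borate–peroxide hydroxylation of aryllithiums. No ring is closed and no stereocenter is formed. The selectivity needed is regiochemical (which aryne carbon is attacked), secured by the 3-methoxy group, and chemoselective (4 rather than 5 as the nucleophile), secured by slow inverse addition of cold 5 to a twofold amount of the less hindered and more nucleophilic 4; the surplus of 4 ends as a monocyclic phenol to be removed by chromatography.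

Step 3
Reactants: 9 3,3'-dimethoxy-2'-(methoxymethoxy)biphenyl-2-ol
Product: 10 3,3'-dimethoxybiphenyl-2,2'-diol
Conditions: 3 M aq. HCl, MeOH, 50 °C
Reagents that add atoms: none
Why: Acid-catalysed acetal exchange of the MOM ether with methanol frees the second phenol; aryl methyl ethers are untouched under these conditions.

Step 4
Reactants: 10 3,3'-dimethoxybiphenyl-2,2'-diol
Product: 11 5,5'-dibromo-3,3'-dimethoxybiphenyl-2,2'-diol
Conditions: NBS (2.05 equiv), MeCN, −10 to 0 °C, dark
Reagents that add atoms: N-bromosuccinimide, O=C1CCC(=O)N1Br
Why: Electrophilic aromatic bromination; in each ring the free hydroxyl group is the dominant director and both of its ortho positions are substituted, so bromine should enter at C5, para to OH, as in the para-bromination of guaiacol-type phenols.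

Step 5
Reactants: 11 5,5'-dibromo-3,3'-dimethoxybiphenyl-2,2'-diol; 12 methyl acrylate
Product: 13 dimethyl (2E,2'E)-3,3'-(6,6'-dihydroxy-5,5'-dimethoxybiphenyl-3,3'-diyl)bis(prop-2-enoate)
Conditions: 12 (4 equiv), Pd(OAc)2 (5 mol %), P(o-tol)3 (20 mol %), Et3N, DMF, 100 °C, argon
Reagents that add atoms: none
Why: Twofold Heck reaction: Pd(OAc)2, a divalent palladium precatalyst, is reduced in situ to zerovalent palladium, which inserts into each C–Br bond; syn carbopalladation of the acrylate and syn beta-hydride elimination give the E-cinnamates. Free 4-bromophenols are established Heck substrates with the bulky P(o-tol)3 ligand.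

Step 6
Reactants: 13 dimethyl (2E,2'E)-3,3'-(6,6'-dihydroxy-5,5'-dimethoxybiphenyl-3,3'-diyl)bis(prop-2-enoate)
Product: 14 dimethyl 3,3'-(6,6'-dihydroxy-5,5'-dimethoxybiphenyl-3,3'-diyl)dipropanoate
Conditions: H2 (1 atm), 10% Pd/C, MeOH–EtOAc, rt
Reagents that add atoms: none
Why: Heterogeneous catalytic hydrogenation of the two conjugated alkenes; arenes, aryl ethers, phenols and esters are inert under these conditions, and no stereocenter is formed.

Step 7
Reactants: 14 dimethyl 3,3'-(6,6'-dihydroxy-5,5'-dimethoxybiphenyl-3,3'-diyl)dipropanoate
Product: 15 3,3'-(6,6'-dihydroxy-5,5'-dimethoxybiphenyl-3,3'-diyl)dipropanoic acid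
Conditions: LiOH·H2O (6 equiv), degassed THF–H2O, rt, argon; then 1 M HCl to pH 2
Reagents that add atoms: lithium hydroxide, [Li+].[OH-]
Why: Saponification of the two unhindered methyl esters by acyl–oxygen cleavage, with acidification to release the diacid; degassing protects the intermediate electron-rich phenolates from air oxidation.

## Compound list

1 | guaiacol (2-methoxyphenol) | COc1ccccc1O | starting material
2 | 1-methoxy-2-(methoxymethoxy)benzene | COCOc1ccccc1OC | intermediate
3 | 3-fluoroanisole | COc1cccc(F)c1 | starting material
4 | [3-methoxy-2-(methoxymethoxy)phenyl]lithium | [Li]c1cccc(OC)c1OCOC | intermediate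
5 | (2-fluoro-6-methoxyphenyl)lithium (2-lithio-3-fluoroanisole) | [Li]c1c(F)cccc1OC | intermediate
6 | 3-methoxybenzyne (1,2-didehydro-3-methoxybenzene) | COC1=CC=CC#C1 | intermediate
7 | [3,3'-dimethoxy-2'-(methoxymethoxy)biphenyl-2-yl]lithium | [Li]c1c(OC)cccc1-c1cccc(OC)c1OCOC | intermediate
8 | lithium [3,3'-dimethoxy-2'-(methoxymethoxy)biphenyl-2-yl]trimethoxyborate | [Li+].CO[B-](OC)(OC)c1c(OC)cccc1-c1cccc(OC)c1OCOC | intermediate
9 | 3,3'-dimethoxy-2'-(methoxymethoxy)biphenyl-2-ol | COCOc1c(OC)cccc1-c1cccc(OC)c1O | intermediate
10 | 3,3'-dimethoxybiphenyl-2,2'-diol | COc1cccc(-c2cccc(OC)c2O)c1O | intermediate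
11 | 5,5'-dibromo-3,3'-dimethoxybiphenyl-2,2'-diol | COc1cc(Br)cc(-c2cc(Br)cc(OC)c2O)c1O | intermediate
12 | methyl acrylate | C=CC(=O)OC | starting material
13 | dimethyl (2E,2'E)-3,3'-(6,6'-dihydroxy-5,5'-dimethoxybiphenyl-3,3'-diyl)bis(prop-2-enoate) | COC(=O)/C=C/c1cc(OC)c(O)c(-c2cc(/C=C/C(=O)OC)cc(OC)c2O)c1 | intermediate
14 | dimethyl 3,3'-(6,6'-dihydroxy-5,5'-dimethoxybiphenyl-3,3'-diyl)dipropanoate | COC(=O)CCc1cc(OC)c(O)c(-c2cc(CCC(=O)OC)cc(OC)c2O)c1 | intermediate
15 | 3,3'-(6,6'-dihydroxy-5,5'-dimethoxybiphenyl-3,3'-diyl)dipropanoic acid | COc1cc(CCC(=O)O)cc(-c2cc(CCC(=O)O)cc(OC)c2O)c1O | target

## Step count and least certain steps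

Total steps: 7. Longest linear sequence: 7 steps (1 to 2 to 9 to 10 to 11 to 13 to 14 to 15); 3 and 12 enter as purchased.

**Step 2 (key step).** Two processes are most likely to erode it. The first is capture of the aryne by its own lithiated precursor before the intended nucleophile reaches it. The second is proton transfer to the hindered 2-biaryllithium before borylation, which would give the biaryl without its oxygen. Fallback: the two bonds are made separately by cross-coupling. Setting out from 2, ortho-lithiation (n-BuLi, THF, 0 °C), quench with B(OMe)3 and mild aqueous work-up should give [3-methoxy-2-(methoxymethoxy)phenyl]boronic acid F1. Suzuki–Miyaura coupling of this with purchased 2-bromo-6-methoxyphenol F2 (Pd(OAc)2, 2-dicyclohexylphosphino-2',6'-dimethoxybiphenyl, K3PO4, toluene–water, 80 °C) should deliver the same mono-MOM biphenol, so the route is rejoined at 9.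

**Step 5.** The likely failure is stalling after the first vinylation. The chelating 2,2'-biphenolate formed under the basic conditions can sequester palladium, and oxidative addition into a phenoxide-rich ring is slow, so protodebromination may compete. Fallback: the phenols are masked as electron-poorer esters. Setting out from 11, acetylation (Ac2O, pyridine) should give 5,5'-dibromo-3,3'-dimethoxybiphenyl-2,2'-diyl diacetate F4. The same Heck reaction with 12 should then give dimethyl (2E,2'E)-3,3'-(6,6'-diacetoxy-5,5'-dimethoxybiphenyl-3,3'-diyl)bis(prop-2-enoate) F5, and brief methanolysis (K2CO3, MeOH, 0 °C) returns to the route at 13.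

**Step 4.** The likely failures are attack of the halogenating agent para to the methoxy group instead of para to the hydroxyl, and overbromination or oxidation of the very electron-rich bisphenol. Fallback: the para position is functionalised with carbon instead of halogen. Setting out from 10, Duff formylation (hexamethylenetetramine, CF3CO2H, reflux, then aqueous acid) should give 6,6'-dihydroxy-5,5'-dimethoxybiphenyl-3,3'-dicarbaldehyde F3. Twofold Wittig olefination with the stabilised ylide methyl (triphenylphosphoranylidene)acetate in hot toluene should then give the E,E-bis-acrylate, rejoining the route at 13 and bypassing steps 4 and 5.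

**Step 7.** The likely failure is oxidative degradation of the bis-phenolate by traces of air during alkaline hydrolysis, giving coloured quinonoid material that is hard to remove from a polar diacid. Fallback: the acid is released without base. Setting out from 11, the Heck reaction of step 5 is run with benzyl acrylate F6 in place of 12 to give dibenzyl (2E,2'E)-3,3'-(6,6'-dihydroxy-5,5'-dimethoxybiphenyl-3,3'-diyl)bis(prop-2-enoate) F7. Hydrogenation over 10% Pd/C then saturates both alkenes and cleaves both benzyl esters in one operation, arriving directly at 15.

## Further compounds

F1 | step 2 | [3-methoxy-2-(methoxymethoxy)phenyl]boronic acid | OB(O)c1cccc(OC)c1OCOC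
F2 | step 2 | 2-bromo-6-methoxyphenol (purchased) | COc1cccc(Br)c1O
F3 | step 4 | 6,6'-dihydroxy-5,5'-dimethoxybiphenyl-3,3'-dicarbaldehyde | COc1cc(C=O)cc(-c2cc(C=O)cc(OC)c2O)c1O
F4 | step 5 | 5,5'-dibromo-3,3'-dimethoxybiphenyl-2,2'-diyl diacetate | COc1cc(Br)cc(-c2cc(Br)cc(OC)c2OC(C)=O)c1OC(C)=O
F5 | step 5 | dimethyl (2E,2'E)-3,3'-(6,6'-diacetoxy-5,5'-dimethoxybiphenyl-3,3'-diyl)bis(prop-2-enoate) | COC(=O)/C=C/c1cc(OC)c(OC(C)=O)c(-c2cc(/C=C/C(=O)OC)cc(OC)c2OC(C)=O)c1
F6 | step 7 | benzyl acrylate (purchased) | C=CC(=O)OCc1ccccc1
F7 | step 7 | dibenzyl (2E,2'E)-3,3'-(6,6'-dihydroxy-5,5'-dimethoxybiphenyl-3,3'-diyl)bis(prop-2-enoate) | O=C(/C=C/c1cc(OC)c(O)c(-c2cc(/C=C/C(=O)OCc3ccccc3)cc(OC)c2O)c1)OCc1ccccc1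
A1 | alternative 1 | 5,5'-bis[(dimethylamino)methyl]-3,3'-dimethoxybiphenyl-2,2'-diol | CN(C)Cc1cc(OC)c(O)c(-c2cc(CN(C)C)cc(OC)c2O)c1
A2 | alternative 1 | sodium dimethyl malonate | [Na+].COC(=O)[CH-]C(=O)OC
A3 | alternative 1 | tetramethyl 2,2'-[(6,6'-dihydroxy-5,5'-dimethoxybiphenyl-3,3'-diyl)bis(methylene)]dimalonate | COC(=O)C(Cc1cc(OC)c(O)c(c1)-c1cc(CC(C(=O)OC)C(=O)OC)cc(OC)c1O)C(=O)OC
A4 | alternative 2 | 2,2'-bis(allyloxy)-3,3'-dimethoxybiphenyl | C=CCOc1c(OC)cccc1-c1cccc(OC)c1OCC=C
A5 | alternative 2 | 5,5'-diallyl-3,3'-dimethoxybiphenyl-2,2'-diol (dehydrodieugenol) | C=CCc1cc(OC)c(O)c(c1)-c1cc(CC=C)cc(OC)c1O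
A6 | alternative 3 | 3,3'-dimethoxy-2,2'-bis(methoxymethoxy)-5,5'-divinylbiphenyl | C=Cc1cc(OC)c(OCOC)c(-c2cc(C=C)cc(OC)c2OCOC)c1
A7 | alternative 3 | carbon dioxide | O=C=O
A8 | alternative 3 | 3,3'-[5,5'-dimethoxy-6,6'-bis(methoxymethoxy)biphenyl-3,3'-diyl]dipropanoic acid | COCOc1c(OC)cc(CCC(=O)O)cc1-c1cc(CCC(=O)O)cc(OC)c1OCOC
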